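The readings are simulated on assumed constants; scatter was added.

Late in Tuesday's run the starting complex stands still, 40.4 % at 2.00 min and 39.3 % at 3.00 min. Counting one ligand per complex gone and more for the higher exchanges, the readings account for 96.4 % of its ligand charge, so I take these flasks to stop when their incoming ligand is used.

| flask | starting complex | incoming ligand | capture agent | temperature | remark | time |
|---|---|---|---|---|---|---|
| Monday's | 5.0 × 10⁻⁴ M | 0.525 mM | 0.010 mM | 95 °C | run made earlier |  |
| Tuesday's | 5.0 × 10⁻⁴ M | 0.35 mM | 0.010 mM | 106 °C | run made earlier |  |
| Wednesday's | 5.0 × 10⁻⁴ M | 0.79 mM | 0.010 mM | 95 °C | run made earlier |  |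
| alder | 5.0 × 10⁻⁴ M | 0.525 mM | 0.0100 mM | 100 °C | everything together at the start | 3.0 min |
| larch | 5.0 × 10⁻⁴ M | 0.525 mM (fed, over 2.0 min) | 0.0100 mM | 100 °C | all else is in the flask from the start; the feed brings no volume worth counting | 3.0 min |
| birch | 5.0 × 10⁻⁴ M | 0.525 mM (fed, over 2.0 min) | 0.0100 mM |  | the addition at 60 °C, then warmed to 100 °C; the feed brings no volume worth counting | 3.0 min |
| maple | 5.0 × 10⁻⁴ M (in portions, 4, over 2.0 min) | 0.525 mM | 0.0100 mM | 100 °C | first portion at the start, last at 2.0 min | 3.0 min |

- Monday's (time / min: complex with three exchanged / %, complex with four exchanged / %, starting complex / %): 0.250: 1.1, 0.2, 67.2; 0.333: 1.0, 0, 60.0; 0.500: 1.7, 0.2, 50.4; 0.833: 3.1, 0.4, 38.7; 1.33: 5.1, 1.1, 30.1; 2.00: 6.8, 1.4, 24.6; 3.00: 7.3, 1.8, 20.7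
- Tuesday's (time / min: complex with three exchanged / %, complex with four exchanged / %, starting complex / %): 0.250: 0.3, 0, 71.0; 0.333: 0.7, 0, 64.8; 0.500: 1.5, 0, 57.5; 0.833: 2.3, 0.6, 48.9; 1.33: 2.5, 0, 43.3; 2.00: 3.3, 0.1, 40.4; 3.00: 3.1, 0.2, 39.3
- Wednesday's (time / min: complex with three exchanged / %, complex with four exchanged / %, starting complex / %): 0.417: 2.8, 0.5, 40.0; 0.833: 7.4, 1.3, 22.5; 1.33: 10.2, 2.8, 14.1; 1.50: 11.8, 3.5, 12.7; 2.00: 12.7, 4.8, 9.3; 2.50: 13.4, 6.9, 7.6; 3.00: 14.3, 7.1, 6.0

(readings scatter by 0.3 percentage points)

* the flask that comes out highest in share of complex with three exchanged in complex with three exchanged plus complex with four exchanged, or "all alike" when all lie within 1.5 percentage points (alder / larch / birch / maple / all alike)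
* share of complex with three exchanged in complex with three exchanged plus complex with four exchanged at the end, alder
* share of complex with three exchanged in complex with three exchanged plus complex with four exchanged at the end, larch
* share of complex with three exchanged in complex with three exchanged plus complex with four exchanged at the end, birch
* share of complex with three exchanged in complex with three exchanged plus complex with four exchanged at the end, maple

- what was read earlier has a scatter of 0.3 percentage points, one standard deviation

That gives two versions I can solve in my head. For the late one, Monday's last reading, at the same charges though a cooler temperature, gives a share of 80.2 %. This is the stop-share, the selectivity I read late on for a flask with its whole charge in from the start; it is a reading from two small numbers, each with a scatter of 0.3 percentage points. Monday's readings there account for 94.6 % of the ligand, so the share in that flask may still fall a little. In the early version complex with four exchanged still trails, and Monday's reading at 0.833 min gives 88.6 %.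

I expect larch and birch, whose ligand is fed, to read between these at 3.0 min, nearer the early end the more ligand they still hold. A slow feed holds ligand back and a cold feed should hold it back further, so my order is birch, larch, alder, with alder near the stop-share. Maple is another case: its first portion meets the whole ligand charge. I mark it by Wednesday's run, richer in ligand, which ends at 66.8 %.

The forecast, which parts from me on birch, says larch, with alder 82 %, larch 83 %, birch 78 % and maple 70 %, reasoning “so slow feed changes little”.

The flasks give alder 79.0 %, larch 81.5 %, birch 84.0 % and maple 66.4 %, so the highest is birch.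

    complex with one exchanged + incoming ligand → leaving ligand + complex with two exchanged (k = 11.0 /M/s, Ea = 36.0 kJ/mol)
    complex with one exchanged + capture agent → trapped intermediate (k = 190 /M/s, Ea = 36.0 kJ/mol)
    starting complex + incoming ligand → leaving ligand + complex with one exchanged (k = 73.0 /M/s, Ea = 35.0 kJ/mol)
    complex with three exchanged + incoming ligand → leaving ligand + complex with four exchanged (k = 32.0 /M/s, Ea = 58.0 kJ/mol)
    complex with two exchanged + incoming ligand → leaving ligand + complex with three exchanged (k = 680 /M/s, Ea = 43.0 kJ/mol)
    (constants at 100 °C)

At 2.00 min birch still holds 64.7 % of its ligand, whose half-life by the step to complex with one exchanged, 0.49 min, is shorter than the 1.00 min that remain, and at 3.00 min birch has 18.3 % of it left and reads 84.0 %, above the stop-share of 80.2 %. Left to 30.0 min, birch comes down to 78.3 %, and larch, which reads 81.5 % at 3.00 min with 10.9 % of its ligand left, comes down to 78.1 %.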